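A direct plan would close ring C by a chiral-acid-catalysed oxa-[4+2] cycloaddition: the bis-silylated salicylaldehyde A1 would be turned in the flask into the methoxy ortho-quinone methide A2, which would add 4-methoxy-3-prenylstyrene A3 to give the 2,4-cis 4-methoxyflavan A4.
Hydrolysis to the flavan-4-ol A5, oxidation to the silylated flavanone A6 and desilylation would then finish the target.
Its weakest steps would be:
- The cycloaddition: an intermolecular, enantioselective reaction of this kind has no close precedent, C2 would depend on endo/exo control, and the acid would have to spare the prenyl alkene and keep the styrene from oligomerising.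
- The hydrolysis and oxidation at C4: a stereocentre would be made at C4 only to be erased, and two steps plus a separation of the trans isomer would build nothing.
- The prenyl–aryl Suzuki coupling that makes A3: branched prenyl transfer and Heck reaction at the vinyl group would both threaten a simple fragment.

**Retrosynthetic overview**
- The only stereocentre, C2, carries ring B, so the route cuts the C2–C1' bond: ring C is present from the start as the flat, weakly aromatic γ-pyrone of a 5,7-dioxygenated chromone, and its C2=C3 bond is arylated enantioselectively.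
- Ring order: rings A and C are bought fused (5,7-dihydroxychromone) and no ring is closed in the route; ring B arrives last as the complete 4-methoxy-3-prenylphenylboronic acid.
- The prenyl group is placed on C3' of a simple anisole by iodine–magnesium exchange and copper-catalysed allylic substitution, with no styrene present.
- C2 is set directly at the C4 ketone oxidation state, so no C4 stereocentre is made and erased, and the prenyl alkene never has to compete with a second alkene.

Key step: step 4

Assumption: the (R)-ligand is chosen from the accepted facial model for cyclic enones (aryl delivered to the alkene face remote from the tert-butyl group), which points to the 2S product; if the sense proved opposite, the equally available (S)-ligand would be used.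

Step 1
Reactants: 1 4-bromo-2-iodo-1-methoxybenzene (4-bromo-2-iodoanisole); 2 1-bromo-3-methylbut-2-ene (prenyl bromide)
Product: 4 4-bromo-1-methoxy-2-(3-methylbut-2-en-1-yl)benzene, via (5-bromo-2-methoxyphenyl)magnesium chloride 3 (not isolated)
Conditions: i-PrMgCl·LiCl (1.05 equiv), THF, −15 °C; then Li2CuCl4 (3 mol%), 2 (1.2 equiv), −15 °C to rt
Reagents that add atoms: none
Why: Iodine–magnesium exchange is far faster at the C–I bond ortho to the methoxy group than at the C–Br bond, and the copper-catalysed allylic substitution of the aryl Grignard reagent on the primary allylic bromide should occur at the unhindered CH2 terminus to give the linear prenyl arene.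

Step 2
Reactants: 4 4-bromo-1-methoxy-2-(3-methylbut-2-en-1-yl)benzene
Product: 7 [4-methoxy-3-(3-methylbut-2-en-1-yl)phenyl]boronic acid, via [4-methoxy-3-(3-methylbut-2-en-1-yl)phenyl]lithium 5 (not isolated), via lithium triisopropoxy[4-methoxy-3-(3-methylbut-2-en-1-yl)phenyl]borate 6 (not isolated)
Conditions: n-BuLi (1.05 equiv), THF, −78 °C; B(Oi-Pr)3 (1.5 equiv), −78 °C to rt; aq. HCl (1 M), 0 °C
Reagents that add atoms: triisopropyl borate, CC(C)OB(OC(C)C)OC(C)C; water, O
Why: Bromine–lithium exchange, borylation with a trialkyl borate and hydrolysis of the ate complex form a routine sequence to which the methyl ether and the isolated trisubstituted alkene are inert at low temperature.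

Step 3
Reactants: 8 5,7-dihydroxy-4H-chromen-4-one (5,7-dihydroxychromone)
Product: 9 5,7-bis(triisopropylsilyloxy)-4H-chromen-4-one
Conditions: i-Pr3SiOTf (2.4 equiv), 2,6-lutidine (4 equiv), CH2Cl2, 0 °C to rt
Reagents that add atoms: triisopropylsilyl trifluoromethanesulfonate, CC(C)[Si](OS(=O)(=O)C(F)(F)F)(C(C)C)C(C)C
Why: Silyl ether formation with a silyl triflate is forceful enough to cap the 5-hydroxyl that is hydrogen-bonded to the C4 carbonyl as well as the acidic 7-hydroxyl, and the bulky triisopropylsilyl ethers should survive the warm, wet, weakly acidic medium of the next step.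

Step 4
Reactants: 9 5,7-bis(triisopropylsilyloxy)-4H-chromen-4-one; 7 [4-methoxy-3-(3-methylbut-2-en-1-yl)phenyl]boronic acid (2 equiv)
Product: 10 (2S)-2-[4-methoxy-3-(3-methylbut-2-en-1-yl)phenyl]-5,7-bis(triisopropylsilyloxy)chroman-4-one
Conditions: Pd(OCOCF3)2 (7.5 mol%), (R)-4-tert-butyl-2-(pyridin-2-yl)-4,5-dihydrooxazole (9 mol%), NH4PF6 (30 mol%), H2O (5 equiv), ClCH2CH2Cl, 60 °C
Reagents that add atoms: none
Why: Asymmetric conjugate addition of an arylboronic acid to a chromone under cationic divalent palladium/pyridine–oxazoline catalysis: transmetalation gives an aryl–palladium species, the C2=C3 bond of 9 inserts into it with aryl transfer to C2, and the palladium enolate is protonated by water, so the metal stays divalent and no base is present. The closest known reaction type is this same palladium-catalysed enantioselective arylation of chromones to flavanones, applied here to a 5,7-dioxygenated chromone and an electron-rich 3,4-disubstituted boronic acid. No ring is closed: rings A and C are already in 9, and the step joins ring B through the C2–C1' bond while turning the flat pyranone into the dihydropyranone of the target at the ketone oxidation state. C2 is the only new stereocentre and is set by the catalyst, the tert-butyl group of the ligand blocking one face of the coordinated C2=C3 bond during insertion. The step needs 1,4- over 1,2-addition, insertion of the enone and not of the prenyl alkene, and protonation of the enolate instead of β-hydride elimination to the flavone; the unactivated trisubstituted alkene inserts far more slowly than the enone, water and the ammonium salt speed up protonation, and the silyl ethers keep the acidic 7-OH and the chelating 5-OH/4-oxo pair away from the metal. The base-free, weakly acidic medium should leave the new O1–C2–aryl centre closed, so that the configuration is kept.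

Step 5
Reactants: 10 (2S)-2-[4-methoxy-3-(3-methylbut-2-en-1-yl)phenyl]-5,7-bis(triisopropylsilyloxy)chroman-4-one
Product: 11 4'-O-methyllicoflavanone, (2S)-5,7-dihydroxy-2-[4-methoxy-3-(3-methylbut-2-en-1-yl)phenyl]chroman-4-one
Conditions: Bu4NF (2.4 equiv), AcOH (2.4 equiv), THF, 0 °C
Reagents that add atoms: none
Why: Fluoride cleavage of aryl silyl ethers is fast for silyloxy groups conjugated to the ketone, and the acetic acid buffer releases phenols without forming the C3 enolate, so the retro-oxa-Michael opening that racemises flavanones is not triggered and the prenyl group and methyl ether are untouched.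

**Compound list**
1 | 4-bromo-2-iodo-1-methoxybenzene | COc1ccc(Br)cc1I | starting material
2 | 1-bromo-3-methylbut-2-ene (prenyl bromide) | CC(C)=CCBr | starting material
3 | (5-bromo-2-methoxyphenyl)magnesium chloride | COc1ccc(Br)cc1[Mg]Cl | intermediate
4 | 4-bromo-1-methoxy-2-(3-methylbut-2-en-1-yl)benzene | COc1ccc(Br)cc1CC=C(C)C | intermediate
5 | [4-methoxy-3-(3-methylbut-2-en-1-yl)phenyl]lithium | [Li]c1ccc(OC)c(CC=C(C)C)c1 | intermediate
6 | lithium triisopropoxy[4-methoxy-3-(3-methylbut-2-en-1-yl)phenyl]borate | [Li+].COc1ccc([B-](OC(C)C)(OC(C)C)OC(C)C)cc1CC=C(C)C | intermediate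
7 | [4-methoxy-3-(3-methylbut-2-en-1-yl)phenyl]boronic acid | COc1ccc(B(O)O)cc1CC=C(C)C | intermediate
8 | 5,7-dihydroxy-4H-chromen-4-one | O=c1ccoc2cc(O)cc(O)c12 | starting material
9 | 5,7-bis(triisopropylsilyloxy)-4H-chromen-4-one | O=c1ccoc2cc(O[Si](C(C)C)(C(C)C)C(C)C)cc(O[Si](C(C)C)(C(C)C)C(C)C)c12 | intermediate
10 | (2S)-2-[4-methoxy-3-(3-methylbut-2-en-1-yl)phenyl]-5,7-bis(triisopropylsilyloxy)chroman-4-one | COc1ccc([C@@H]2CC(=O)c3c(O[Si](C(C)C)(C(C)C)C(C)C)cc(O[Si](C(C)C)(C(C)C)C(C)C)cc3O2)cc1CC=C(C)C | intermediate
11 | 4'-O-methyllicoflavanone | COc1ccc([C@@H]2CC(=O)c3c(O)cc(O)cc3O2)cc1CC=C(C)C | target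

Total step count: 5. Longest linear sequence: 4 (steps 1, 2, 4, 5).

**Steps most likely to fail**

1. Step 4. The two donor oxygens on ring A make the chromone a weak acceptor, so protodeboronation of the electron-rich boronic acid may outrun insertion. Facial discrimination may be insufficient, and the doubly activated allylic CH2 of the prenyl group may divert the palladium. The fallback sets out from bromide 4 and chromone 9 and comes back at 10. Magnesium in THF would convert 4 into [4-methoxy-3-(3-methylbut-2-en-1-yl)phenyl]magnesium bromide F1. CuBr·SMe2 (10 mol%) and Me3SiCl would drive its 1,4-addition to 9, giving the racemic silyl enol ether 2-[4-methoxy-3-(3-methylbut-2-en-1-yl)phenyl]-5,7-bis(triisopropylsilyloxy)-4-(trimethylsilyloxy)-2H-chromene F2. Mild aqueous acid would hydrolyse it to racemic 2-[4-methoxy-3-(3-methylbut-2-en-1-yl)phenyl]-5,7-bis(triisopropylsilyloxy)chroman-4-one F3. Preparative chromatography on a cellulose tris(3,5-dimethylphenylcarbamate) phase would then separate the enantiomers and deliver 10.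

2. Step 5. Fluoride may generate phenoxide and enolate faster than the buffer quenches them, so that ring C opens to the chalcone and recloses with erosion of the configuration at C2. The fallback sets out from 8 and comes back at 11, using acid-labile ethers. MOMCl and NaH in DMF would give 5,7-bis(methoxymethoxy)-4H-chromen-4-one F4. The conjugate addition of step 4 with boronic acid 7 would give (2S)-2-[4-methoxy-3-(3-methylbut-2-en-1-yl)phenyl]-5,7-bis(methoxymethoxy)chroman-4-one F5. Dilute HCl in methanol at room temperature would release 11 without any phenoxide being formed.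

3. Step 1. The aryl–copper species may attack the tertiary terminus of the allyl system and give the branched 1,1-dimethylallyl isomer, or the Grignard reagent may homocouple. The fallback sets out from 1 (through Grignard reagent 3) and comes back at 4. Trapping 3 with allyl bromide and Li2CuCl4, which has no regiochemical ambiguity, would give 4-bromo-1-methoxy-2-(prop-2-en-1-yl)benzene F6. Olefin cross-metathesis with excess 2-methylbut-2-ene (second-generation Grubbs catalyst, CH2Cl2, 40 °C) would then build the trisubstituted alkene and give 4.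

**Further compounds**
F1 | step 4 | [4-methoxy-3-(3-methylbut-2-en-1-yl)phenyl]magnesium bromide | COc1ccc([Mg]Br)cc1CC=C(C)C
F2 | step 4 | racemic 2-[4-methoxy-3-(3-methylbut-2-en-1-yl)phenyl]-5,7-bis(triisopropylsilyloxy)-4-(trimethylsilyloxy)-2H-chromene | COc1ccc(C2C=C(O[Si](C)(C)C)c3c(O[Si](C(C)C)(C(C)C)C(C)C)cc(O[Si](C(C)C)(C(C)C)C(C)C)cc3O2)cc1CC=C(C)C
F3 | step 4 | racemic 2-[4-methoxy-3-(3-methylbut-2-en-1-yl)phenyl]-5,7-bis(triisopropylsilyloxy)chroman-4-one | COc1ccc(C2CC(=O)c3c(O[Si](C(C)C)(C(C)C)C(C)C)cc(O[Si](C(C)C)(C(C)C)C(C)C)cc3O2)cc1CC=C(C)C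
F4 | step 5 | 5,7-bis(methoxymethoxy)-4H-chromen-4-one | COCOc1cc(OCOC)c2c(=O)ccoc2c1
F5 | step 5 | (2S)-2-[4-methoxy-3-(3-methylbut-2-en-1-yl)phenyl]-5,7-bis(methoxymethoxy)chroman-4-one | COc1ccc([C@@H]2CC(=O)c3c(OCOC)cc(OCOC)cc3O2)cc1CC=C(C)C
F6 | step 1 | 4-bromo-1-methoxy-2-(prop-2-en-1-yl)benzene | C=CCc1cc(Br)ccc1OC
A1 | direct plan | 2-hydroxy-4,6-bis(tert-butyldimethylsilyloxy)benzaldehyde | O=Cc1c(O)cc(O[Si](C)(C)C(C)(C)C)cc1O[Si](C)(C)C(C)(C)C
A2 | direct plan | 6-(methoxymethylidene)-3,5-bis(tert-butyldimethylsilyloxy)cyclohexa-2,4-dien-1-one | COC=C1C(=O)C=C(O[Si](C)(C)C(C)(C)C)C=C1O[Si](C)(C)C(C)(C)C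
A3 | direct plan | 1-methoxy-2-(3-methylbut-2-enyl)-4-vinylbenzene | C=Cc1ccc(OC)c(CC=C(C)C)c1
A4 | direct plan | (2S,4S)-5,7-bis(tert-butyldimethylsilyloxy)-4,4'-dimethoxy-3'-(3-methylbut-2-enyl)flavan | COc1ccc([C@@H]2C[C@H](OC)c3c(O[Si](C)(C)C(C)(C)C)cc(O[Si](C)(C)C(C)(C)C)cc3O2)cc1CC=C(C)C
A5 | direct plan | (2S)-5,7-bis(tert-butyldimethylsilyloxy)-4'-methoxy-3'-(3-methylbut-2-enyl)flavan-4-ol, C4 epimers | COc1ccc([C@@H]2CC(O)c3c(O[Si](C)(C)C(C)(C)C)cc(O[Si](C)(C)C(C)(C)C)cc3O2)cc1CC=C(C)C
A6 | direct plan | (2S)-5,7-bis(tert-butyldimethylsilyloxy)-4'-methoxy-3'-(3-methylbut-2-enyl)flavanone | COc1ccc([C@@H]2CC(=O)c3c(O[Si](C)(C)C(C)(C)C)cc(O[Si](C)(C)C(C)(C)C)cc3O2)cc1CC=C(C)C
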